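- The zeta run's target falls faster after its highest reading than the alpha run's: between the last two readings the logarithmic slopes are 0.0144 h⁻¹ in the zeta run and 0.00456 h⁻¹ in the alpha run, which looks like a loss that grows with catalyst, although these two charges differ in substrate and reagent as well.

| flask | substrate | reagent | free catalyst | time |
|---|---|---|---|---|
| eta | 0.600 M | 0.900 M | 0.0600 M |  |
| alpha | 0.240 M | 0.540 M | 0.0600 M |  |
| zeta | 0.600 M | 0.900 M | 0.120 M |  |
| epsilon | 0.900 M | 0.900 M | 0.0600 M |  |
| theta | 0.600 M | 0.900 M | 0.210 M | 20 h |

| eta run: time / h | eta run: [target] / M | alpha run: time / h | alpha run: [target] / M | zeta run: time / h | zeta run: [target] / M | epsilon run: time / h | epsilon run: [target] / M |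
|---|---|---|---|---|---|---|---|
| 0.80 | 0.007 | 0.80 | 0.007 | 0.80 | 0.012 | 0.80 | 0.008 |
| 1.3 | 0.017 | 1.3 | 0.012 | 1.3 | 0.041 | 1.3 | 0.020 |
| 2.0 | 0.041 | 2.0 | 0.027 | 2.0 | 0.077 | 2.0 | 0.044 |
| 3.2 | 0.084 | 3.2 | 0.055 | 3.2 | 0.153 | 3.2 | 0.088 |
| 5.0 | 0.137 | 5.0 | 0.095 | 5.0 | 0.260 | 5.0 | 0.151 |
| 8.0 | 0.225 | 8.0 | 0.153 | 8.0 | 0.409 | 8.0 | 0.241 |
| 13 | 0.346 | 13 | 0.191 | 13 | 0.502 | 13 | 0.380 |
| 20 | 0.441 | 20 | 0.185 | 20 | 0.454 | 20 | 0.520 |

(standard deviation of a reading: 0.003 M)

- Overall: substrate + reagent -> target, with free catalyst as catalyst.
- Constant volume, constant temperature.
- The analysis sees a species whether free or bound.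
- An order is taken over about fifteen percent of the charge, up and down.

* the exponent of [substrate] in the starting rate at the charge of the eta run (at the point where two percent of the substrate have become target) (one fixed amount of target, the same in the runs compared)
* the exponent of [reagent] in the starting rate at the charge of the eta run (at the point where two percent of the substrate have become target)
* target in the theta run at 20 h, as a share of the substrate charged

- But a slope is a net figure, loss minus whatever target still arrives, so I take a second way, a balance: if conversion has finished by the last reading, the charge minus that reading is the target lost, and a first-order loss constant is that amount over the area under target against time.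
- By trapezoids the area is 165 M·min in the alpha run, so its constant is 0.0200 h⁻¹.
- In the zeta run, at twice the free catalyst, the area is 432 M·min and the constant is 0.0203 h⁻¹, about the same as alpha's.
- The balances agree across different charges and the slopes part, so I trust the balance and read the slopes as the ones that cheat.
- My carried quantity is the target lifetime, the mean time a target molecule survives, one over the mean constant: 49.7 h.
- I take the share of target surviving as the exponential of minus its mean age in lifetimes. The zeta reading at 20 h then gives a mean age of 13.9 h, so by this estimate the zeta run's target was made on average at 6.15 h.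
- I scale that mean making time inversely with free catalyst, which gives 3.51 h for the theta run, and so my own figure for theta is 71.8%.
- The forecast says 0.13 and 0.28 for the orders and 58% for theta, which is lower than my figure; it argues that “Target falls after its peak, faster with more catalyst”.
- The simulation gives 0.13 and 0.10 for the orders and 72.6% for the theta run.

    active catalyst + substrate → catalyst-substrate complex (8.748 M⁻¹ h⁻¹)
    catalyst-substrate complex + reagent → loaded catalyst (6.696 M⁻¹ h⁻¹)
    loaded catalyst → target + active catalyst (0.7776 h⁻¹)
    free catalyst → active catalyst (1.681 h⁻¹)
    target → decomposed product (0.02005 h⁻¹)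

- The theta run ends 15 percentage points above the forecast, and its shortfall from full yield comes from the loss of target to decomposed product: the theta run gives 72.6% with that step and >99.9% without it, a step whose rate holds no catalyst. In lifetimes, the theta share is 0.320, a mean age of 15.9 h. Counted with the same lifetime, the epsilon run's reading of 0.520 M at 20 h stands for 0.633 M of target made, 70.3% of its substrate charged.

The runs were generated by integration from invented constants, noise included.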